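## The problem

Target 21 is a 3,3,5,5-tetrasubstituted 1,2-dioxolane. C3 carries a methyl group and the acetic acid arm; C5 carries a methyl group and a fifteen-carbon chain with a (7E,9E)-diene and, one methylene further on, a (12Z)-alkene. The only stereocentres are the two quaternary ring carbons, C3 (R) and C5 (S), 1,3-related across the C4 methylene with the two methyl groups trans. Each centre bears one methyl and one methylene-linked substituent of nearly equal size, so neither can direct the other usefully, and the chain offers nothing to relay stereochemical information. The O1–O2 bond forbids dissolving metals, low-valent metal reductants, hydrogenation, hot phosphines and forcing hydride reductions once it is in place, and the skipped triene with its doubly allylic C11 forbids strong acid and electrophilic oxidants late in the route. Once the C3 arm reaches the aldehyde or acid level, O2 sits β to a carbonyl group and can be expelled through an enolate, so the arm should stay a protected alcohol until the chain is finished. What opens the route is that O1–O2–C3, with the C3 methyl and a two-carbon arm, is the peroxide half of the 1,2,4-trioxolane made by ozonising an isoprenol ether. That ring differs from the target ring only in holding O4–C5H2 where C4–C5 must be, and C4–C5 with its methyl and chain is a 2-methylalk-1-ene whose terminal carbon is nucleophilic and whose internal carbon can carry a tertiary cation.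

## Retrosynthesis

**Arm oxidation last (21 to 18).** No skeletal bond is cut in the first move: acid 21 is taken back through aldehyde 20 to alcohol 19 and its silyl ether 18. With a carbonyl group in the arm, O2 becomes a β-leaving group, and an ester arm could not be trusted under the amide base of the olefination that completes the triene. A silyl ether is inert to every reagent used on the chain. The forward steps must oxidise a primary alcohol in two stages without base and without attacking the triene.

**C9=C10 (18 to 13 and 17).** Cutting this double bond lets the (12Z)-alkene arrive ready-made in sulfone 17 and forms the new alkene as E by a Julia–Kocienski olefination of enal 13. Cutting C7=C8 with an eight-carbon allylic sulfone or ylide would give poorer geometry control. Cutting the C8–C9 single bond would call for a metal-catalysed coupling beside a peroxide. The cut removes six carbons and one alkene from the ring-bearing fragment and asks for E-selective olefination of a conjugated aldehyde under conditions that leave O–O alone.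

**C–S bond (17 to 14 and 15).** Sulfone 17 goes back through sulfide 16 to (Z)-hex-3-en-1-ol 14 and thiol 15. The Z geometry is bought, not made. Two routine steps are asked for: a Mitsunobu thioetherification and a sulfur oxidation that spares the alkene.

**C7=C8 (13 to 11 and 12).** The enal is cut to saturated aldehyde 11 and the two-carbon formyl ylide 12. A stabilised ylide gives the E-alkene and adds exactly the two carbons that separate the spacer from the sulfone partner. Aldehyde 11 comes from alcohol 10, and 10 from the doubly silylated dioxolane 9 by removing the more labile silyl group. Alcohol 10 is also the point at which the stereoisomers are parted, because the free hydroxyl is the first useful chromatographic handle.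

**C3–C4 and O1–C5, with a CH2O unit added back (9 to 4 and 8).** This is the key disconnection: dioxolane 9 is traced to ozonide 4 and alkene 8. Cutting both C–O bonds of the peroxide instead would require a stereodefined 1,3-bis-electrophile. Cutting the exocyclic C–C bonds would leave the ring to be made separately and bring in only a short stub of the chain. The chosen cut forms the ring, both quaternary centres and the seven-carbon, oxygen-terminated spacer in one operation from two fragments without defined stereocentres. The forward reaction must ionise the C–O and not the O–O bond of the ozonide, add the alkene in the Markovnikov sense, and close the five-membered ring with loss of the one-carbon fragment. It cannot control configuration, and that cost is paid in step 6.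

**The two fragments (4 to 1; 8 to 5 and 7).** Ozonide 4 comes from silyl ether 2 by ozonolysis in a non-participating solvent, through primary ozonide 3, and 2 comes from isoprenol 1. Alkene 8 is cut at the sp3–sp2 bond next to the double bond into bromide 6 and isopropenyl Grignard reagent 7; 6 is the silyl ether of bromo alcohol 5. Each fragment is two steps from a commodity alcohol. The only demands are that the ozonide be isolated intact and that the cross-coupling tolerate a silyl ether.

## Roads not taken

**Alternative 1:** This road cuts both C–O bonds of the peroxide (O1–C5 and O2–C3) and takes the two oxygens from a silyl-triflate-activated peroxide source (H2O2). The C2-symmetric bis-oxetane A1 would be opened at one tertiary carbon with inversion, and the new hydroperoxide would open the second oxetane 5-exo with inversion, giving diol A2.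
- Merits: both stereocentres come from stereospecific displacements, C2 symmetry makes the two arms equivalent, and no resolution is needed.
- Weak points: substitution at a tertiary oxetane carbon under Lewis acid has carbocation character, so stereochemical fidelity is uncertain. The intermediate tertiary hydroperoxide is exposed to acid-induced fragmentation. Enantiopure A1 needs its own multi-step asymmetric synthesis of two tertiary ether centres. After A2, one two-carbon arm must grow by thirteen carbons, and the first C–C bond has to be made through the base-sensitive β-peroxy aldehyde, followed by chemoselective saturation of an alkene beside O–O.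
- Comparison: if the displacements were clean, this road would be stereochemically superior, with a theoretical throughput of all material against at most a quarter in the chosen plan. The chosen plan sets against that a much shorter path to the ring, a spacer and two differentiated arms delivered directly, and no reliance on stereospecific substitution at tertiary carbon.

**Alternative 2:** This road cuts the two exocyclic bonds C3–CH2 and C5–CH2 and keeps a preformed ring. The symmetrical bis-ketal A3 would be ionised twice in one pot, silyl ketene acetal A4 adding to the first peroxycarbenium ion and allylsilane A5 to the second, to give ester A6; no ring closes.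
- Merits: the ring comes from commodity materials, each substitution type is established on alkoxydioxolanes, and the acid arm arrives at the right oxidation level. That saves a deprotection and two oxidations and avoids the β-peroxy aldehyde.
- Weak points: there is no absolute control and little relative control, so the separation burden equals that of the chosen plan. Two different nucleophiles on a symmetrical bis-electrophile invite crossover products. The allyl group supplies three of fifteen chain carbons, so a long homologation with a chemoselective alkene saturation beside O–O must follow. The enolisable ester arm would have to survive the strong base of the triene-forming olefination.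
- Comparison: this road equals the chosen plan on stereochemistry and is better on ring access and arm oxidation level. The chosen plan sets against it the seven-carbon spacer installed during ring formation and an arm that cannot enolise until the last step.

**Alternative 3:** This road cuts O1–C5 and C5–CH2 and presets C3. A silyl triflate (Me3SiOTf) would close the silylperoxy group of the (S)-ketone A7 onto its methyl ketone, ionise the resulting silyloxy ketal, and let allylsilane A5 add to C5 trans to the silyloxyethyl arm, giving A8.
- Merits: the absolute configuration at C3 is carried in, C5 is set by substrate control, and both events have close precedent.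
- Weak points: enantiopure A7 requires asymmetric construction of a tertiary C–OO bond, which is long and itself prone to stereochemical leakage. Facial discrimination at C5 rests on methyl against a methylene-linked arm across the ring, so a diastereomer separation is likely still needed. The allyl stub again demands a twelve-carbon elongation beside the peroxide.
- Comparison: this road is better than the chosen plan in stereochemical logic and in precedent, and it needs no resolution. The chosen plan sets against it brevity (ring, both quaternary centres and spacer in one step from two-step fragments), no handling of free tertiary hydroperoxides, and a chain terminus that is already an oxygen handle. It pays with an unprecedented step and the loss of the unwanted stereoisomers.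

Key step: step 5

Remark: parting the stereoisomers (cis from trans on silica, enantiomers on a chiral phase) is treated as part of the isolation in step 6 and is not counted as a step; which antipode is carried on would be settled by comparing computed and recorded vibrational circular dichroism of 10 and checked against the sign of rotation of the natural acid at 21.

Abbreviations: TBDPS = tert-butyldiphenylsilyl; TBS = tert-butyldimethylsilyl; PT = 1-phenyl-1H-tetrazol-5-yl; DMP = Dess–Martin periodinane; PPTS = pyridinium p-toluenesulfonate; DIAD = diisopropyl azodicarboxylate.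

## Steps

Step 1
Reactants: 1 3-methylbut-3-en-1-ol
Product: 2 tert-butyl[(3-methylbut-3-en-1-yl)oxy]diphenylsilane
Conditions: TBDPSCl, imidazole, CH2Cl2, 0 °C → rt
Reagents that add atoms: tert-butyl(chloro)diphenylsilane, CC(C)(C)[Si](Cl)(c1ccccc1)c1ccccc1
Why: Imidazole-mediated silylation of an unhindered primary alcohol; the TBDPS ether is chosen because its oxygen is hindered and weakly basic (least able to bind SnCl4 or to trap the C5 cation in step 5) and because it outlasts the acid methanolysis that later frees the chain terminus.

Step 2
Reactants: 2 tert-butyl[(3-methylbut-3-en-1-yl)oxy]diphenylsilane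
Product: 4 tert-butyl[2-(3-methyl-1,2,4-trioxolan-3-yl)ethoxy]diphenylsilane, via primary ozonide 3 (not isolated)
Conditions: O3/O2, pentane, −78 °C, stopped at first persistent blue; N2 purge, warm to rt; SiO2
Reagents that add atoms: ozone, [O-][O+]=O
Why: Criegee ozonolysis in a non-participating solvent: 1,3-dipolar cycloaddition gives primary ozonide 3, which cleaves to a carbonyl oxide and a carbonyl partner that recombine in the solvent cage to the 1,2,4-trioxolane; the electron-rich 1,1-disubstituted alkene reacts far faster than the silicon-bound phenyl rings at −78 °C. The ozonide centre forms racemic, which is immaterial because it is ionised in step 5.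

Step 3
Reactants: 5 7-bromoheptan-1-ol
Product: 6 [(7-bromoheptyl)oxy](tert-butyl)dimethylsilane
Conditions: TBSCl, imidazole, CH2Cl2, 0 °C → rt
Reagents that add atoms: tert-butyl(chloro)dimethylsilane, CC(C)(C)[Si](C)(C)Cl
Why: Standard imidazole-mediated silylation; a primary TBS ether is the silyl group that can later be removed with PPTS in methanol while the TBDPS ether stays.

Step 4
Reactants: 6 [(7-bromoheptyl)oxy](tert-butyl)dimethylsilane; 7 isopropenylmagnesium bromide
Product: 8 tert-butyl(dimethyl)[(8-methylnon-8-en-1-yl)oxy]silane
Conditions: 7 (1.5 equiv), Li2CuCl4 (3 mol %), THF/NMP, 0 °C → rt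
Reagents that add atoms: none
Why: Kochi-type copper-catalysed sp3–sp2 cross-coupling of a primary alkyl bromide with an alkenyl Grignard reagent; NMP as co-solvent keeps the organocopper species active and suppresses elimination and homocoupling, and the silyl ether is inert to the Grignard reagent.

Step 5
Reactants: 4 tert-butyl[2-(3-methyl-1,2,4-trioxolan-3-yl)ethoxy]diphenylsilane; 8 tert-butyl(dimethyl)[(8-methylnon-8-en-1-yl)oxy]silane
Product: 9 tert-butyl{2-[(3S,5S)-5-{7-[tert-butyl(dimethyl)silyl]oxyheptyl}-3,5-dimethyl-1,2-dioxolan-3-yl]ethoxy}diphenylsilane (formed together with its enantiomer and the racemic cis isomer; the mixture is carried into step 6)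
Conditions: 8 (1.5 equiv), SnCl4 (1.2 equiv), CH2Cl2, −78 °C; aq. NaHCO3 quench at −78 °C
Reagents that add atoms: none
Why: Proposed new method: SnCl4 should bind the ring ether oxygen O4 of 4 and cleave its bond to the fully substituted carbon, since only that heterolysis gives a tertiary peroxycarbenium ion, whose distal peroxide oxygen remains tied to a CH2O–SnCl4 unit. The terminal CH2 of 8 then adds to C3 in the Markovnikov sense (C3–C4 bond), the tertiary cation at C5 is captured by the distal peroxide oxygen (O1–C5 bond), and the resulting oxonium ion sheds formaldehyde as its SnCl4 complex. The closest known reaction types are the SnCl4-mediated conversion of ozonides and allyltrimethylsilane into 1,2-dioxolanes and the [3+2] annulation of silylperoxy ketal-derived peroxycarbenium ions with alkenes; new here is the pairing of an ozonide as cation source with an unactivated 2-methylalk-1-ene, so that formaldehyde and not a silyl group is the fragment lost. The one ring closes in a polar stepwise (3+2) annulation whose last event is attack of O1 on a free tertiary carbocation through a five-membered transition state, followed by Grob-type loss of CH2O. C3 is set when the alkene meets either face of the planar peroxycarbenium ion and C5 when O1 closes on either face of the planar cation; nothing in 4 or 8 controls either event, because a methyl and a methylene-linked chain present almost the same steric demand, so 9 is expected together with its enantiomer and the racemic cis pair. What the step does need is chemoselectivity: C–O and not O–O heterolysis of the ozonide (a mild Lewis acid at −78 °C), ring closure ahead of proton loss or chloride capture at C5 (the peroxide oxygen is held five atoms away), no capture of the C5 cation by the arm oxygen (the TBDPS ether is hindered and weakly basic, and that closure would be six-membered), and survival of the primary TBS ether (short contact, cold bicarbonate quench).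

Step 6
Reactants: 9 tert-butyl{2-[(3S,5S)-5-{7-[tert-butyl(dimethyl)silyl]oxyheptyl}-3,5-dimethyl-1,2-dioxolan-3-yl]ethoxy}diphenylsilane (as the four-isomer mixture from step 5)
Product: 10 7-[(3S,5S)-5-{2-[tert-butyl(diphenyl)silyl]oxyethyl}-3,5-dimethyl-1,2-dioxolan-3-yl]heptan-1-ol
Conditions: PPTS (cat.), MeOH, rt; then SiO2 HPLC (trans from cis); then preparative HPLC on cellulose tris(3,5-dimethylphenylcarbamate), hexane/i-PrOH
Reagents that add atoms: none
Why: Acid-catalysed methanolysis removes the unhindered primary TBS group much faster than the TBDPS group and leaves the peroxide untouched; no stereocentre is formed, the (3S,5S) isomer being selected from the four made in step 5. The trans pair should part from the cis pair on silica (trans is expected to show near-equivalent H-4 protons, cis a widely split pair), and the enantiomers should part on a polysaccharide carbamate phase, where the free hydroxyl and the phenyl groups next to the arm-bearing centre offer hydrogen-bond and π contacts.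

Step 7
Reactants: 10 7-[(3S,5S)-5-{2-[tert-butyl(diphenyl)silyl]oxyethyl}-3,5-dimethyl-1,2-dioxolan-3-yl]heptan-1-ol
Product: 11 7-[(3S,5S)-5-{2-[tert-butyl(diphenyl)silyl]oxyethyl}-3,5-dimethyl-1,2-dioxolan-3-yl]heptanal
Conditions: DMP, CH2Cl2, 0 °C → rt
Reagents that add atoms: none
Why: Dess–Martin oxidation of a primary alcohol to the aldehyde is neutral to mildly acidic and non-reductive, so neither the O–O bond nor the TBDPS ether is at risk.

Step 8
Reactants: 11 7-[(3S,5S)-5-{2-[tert-butyl(diphenyl)silyl]oxyethyl}-3,5-dimethyl-1,2-dioxolan-3-yl]heptanal; 12 2-(triphenylphosphoranylidene)acetaldehyde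
Product: 13 (2E)-9-[(3S,5S)-5-{2-[tert-butyl(diphenyl)silyl]oxyethyl}-3,5-dimethyl-1,2-dioxolan-3-yl]non-2-enal
Conditions: 12 (1.2 equiv), toluene, 70 °C
Reagents that add atoms: none
Why: Wittig olefination with a formyl-stabilised ylide; reversible addition funnels the reaction to the (E)-enal, which sets C7=C8, and the conjugated product is less electrophilic than 11, which limits a second homologation when the ylide is kept near one equivalent. The ylide is a pentavalent phosphorus species and is not expected to deoxygenate a hindered di-tertiary peroxide at this temperature.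

Step 9
Reactants: 14 (3Z)-hex-3-en-1-ol; 15 1-phenyl-1H-tetrazole-5-thiol
Product: 16 5-{[(3Z)-hex-3-en-1-yl]sulfanyl}-1-phenyl-1H-tetrazole
Conditions: PPh3, DIAD, THF, 0 °C → rt
Reagents that add atoms: none
Why: Mitsunobu thioetherification of a primary alcohol with an acidic heteroaryl thiol; the (Z)-alkene is a spectator.

Step 10
Reactants: 16 5-{[(3Z)-hex-3-en-1-yl]sulfanyl}-1-phenyl-1H-tetrazole
Product: 17 5-{[(3Z)-hex-3-en-1-yl]sulfonyl}-1-phenyl-1H-tetrazole
Conditions: (NH4)6Mo7O24·4H2O (cat.), 30% H2O2, EtOH, 0 °C → rt
Reagents that add atoms: hydrogen peroxide, OO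
Why: Molybdate-catalysed oxidation with H2O2 takes the sulfide through the sulfoxide to the sulfone; sulfur is oxidised much faster than an unactivated 1,2-dialkyl alkene under these conditions.

Step 11
Reactants: 13 (2E)-9-[(3S,5S)-5-{2-[tert-butyl(diphenyl)silyl]oxyethyl}-3,5-dimethyl-1,2-dioxolan-3-yl]non-2-enal; 17 5-{[(3Z)-hex-3-en-1-yl]sulfonyl}-1-phenyl-1H-tetrazole
Product: 18 tert-butyl{2-[(3S,5S)-3,5-dimethyl-5-[(7E,9E,12Z)-pentadeca-7,9,12-trien-1-yl]-1,2-dioxolan-3-yl]ethoxy}diphenylsilane
Conditions: 17, KN(SiMe3)2, DME, −60 °C; then 13, −60 °C → rt; aq. NH4Cl
Reagents that add atoms: none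
Why: Julia–Kocienski olefination: the potassium salt of PT sulfone 17 adds to enal 13, the adduct undergoes Smiles rearrangement and anti-elimination of SO2 and tetrazolate, and the potassium counter-ion in DME favours the open transition state that leads to the (E)-alkene at C9=C10; the (7E)- and (12Z)-alkenes are not touched. With the arm still a silyl ether there is no carbonyl β to the ring oxygen, so the base has no way to open the dioxolane.

Step 12
Reactants: 18 tert-butyl{2-[(3S,5S)-3,5-dimethyl-5-[(7E,9E,12Z)-pentadeca-7,9,12-trien-1-yl]-1,2-dioxolan-3-yl]ethoxy}diphenylsilane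
Product: 19 2-[(3S,5S)-3,5-dimethyl-5-[(7E,9E,12Z)-pentadeca-7,9,12-trien-1-yl]-1,2-dioxolan-3-yl]ethan-1-ol
Conditions: Bu4NF, AcOH, THF, 0 °C → rt
Reagents that add atoms: none
Why: Fluoride-induced cleavage of the TBDPS ether, buffered with acetic acid; the tetrasubstituted dioxolane has no hydrogen on its oxygen-bearing carbons, so base-induced Kornblum–DeLaMare fragmentation is not possible, and the triene is inert.

Step 13
Reactants: 19 2-[(3S,5S)-3,5-dimethyl-5-[(7E,9E,12Z)-pentadeca-7,9,12-trien-1-yl]-1,2-dioxolan-3-yl]ethan-1-ol
Product: 20 [(3R,5S)-3,5-dimethyl-5-[(7E,9E,12Z)-pentadeca-7,9,12-trien-1-yl]-1,2-dioxolan-3-yl]acetaldehyde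
Conditions: DMP, CH2Cl2, 0 °C; used crude
Reagents that add atoms: none
Why: Dess–Martin oxidation stops at the aldehyde under non-basic conditions, which matters because 20 carries the ring oxygen β to the carbonyl group and would open by E1cB elimination under base; it is therefore taken on without chromatography. The C3 descriptor changes from S to R only because the arm gains CIP priority; the centre itself is untouched.

Step 14
Reactants: 20 [(3R,5S)-3,5-dimethyl-5-[(7E,9E,12Z)-pentadeca-7,9,12-trien-1-yl]-1,2-dioxolan-3-yl]acetaldehyde
Product: 21 [(3R,5S)-3,5-dimethyl-5-[(7E,9E,12Z)-pentadeca-7,9,12-trien-1-yl]-1,2-dioxolan-3-yl]acetic acid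
Conditions: NaClO2, NaH2PO4, 2-methylbut-2-ene, t-BuOH/H2O, 0 °C
Reagents that add atoms: sodium chlorite, [Na+].[O-]Cl=O
Why: Pinnick (Lindgren–Kraus) oxidation converts the aldehyde into the acid at about pH 4, where neither enolisation nor acid-induced ionisation of the peroxide is expected; 2-methylbut-2-ene in large excess removes HOCl before it can add to the triene. No stereocentre is touched, so 21 keeps the configuration selected in step 6.

## Compound list

1 | 3-methylbut-3-en-1-ol | C=C(C)CCO | starting material
2 | tert-butyl[(3-methylbut-3-en-1-yl)oxy]diphenylsilane | C=C(C)CCO[Si](c1ccccc1)(c1ccccc1)C(C)(C)C | intermediate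
3 | tert-butyl[2-(4-methyl-1,2,3-trioxolan-4-yl)ethoxy]diphenylsilane (primary ozonide, racemic, not isolated) | CC1(CCO[Si](c2ccccc2)(c2ccccc2)C(C)(C)C)COOO1 | intermediate
4 | tert-butyl[2-(3-methyl-1,2,4-trioxolan-3-yl)ethoxy]diphenylsilane (racemic) | CC1(CCO[Si](c2ccccc2)(c2ccccc2)C(C)(C)C)OCOO1 | intermediate
5 | 7-bromoheptan-1-ol | OCCCCCCCBr | starting material
6 | [(7-bromoheptyl)oxy](tert-butyl)dimethylsilane | BrCCCCCCCO[Si](C)(C)C(C)(C)C | intermediate
7 | isopropenylmagnesium bromide | C=C(C)[Mg]Br | starting material
8 | tert-butyl(dimethyl)[(8-methylnon-8-en-1-yl)oxy]silane | C=C(C)CCCCCCCO[Si](C)(C)C(C)(C)C | intermediate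
9 | tert-butyl{2-[(3S,5S)-5-{7-[tert-butyl(dimethyl)silyl]oxyheptyl}-3,5-dimethyl-1,2-dioxolan-3-yl]ethoxy}diphenylsilane (methyl groups trans; carried as a mixture with its enantiomer and the cis racemate until step 6) | CC(C)(C)[Si](C)(C)OCCCCCCC[C@@]1(C)C[C@](C)(CCO[Si](c2ccccc2)(c2ccccc2)C(C)(C)C)OO1 | intermediate
10 | 7-[(3S,5S)-5-{2-[tert-butyl(diphenyl)silyl]oxyethyl}-3,5-dimethyl-1,2-dioxolan-3-yl]heptan-1-ol | OCCCCCCC[C@@]1(C)C[C@](C)(CCO[Si](c2ccccc2)(c2ccccc2)C(C)(C)C)OO1 | intermediate
11 | 7-[(3S,5S)-5-{2-[tert-butyl(diphenyl)silyl]oxyethyl}-3,5-dimethyl-1,2-dioxolan-3-yl]heptanal | O=CCCCCCC[C@@]1(C)C[C@](C)(CCO[Si](c2ccccc2)(c2ccccc2)C(C)(C)C)OO1 | intermediate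
12 | 2-(triphenylphosphoranylidene)acetaldehyde | O=CC=P(c1ccccc1)(c1ccccc1)c1ccccc1 | starting material
13 | (2E)-9-[(3S,5S)-5-{2-[tert-butyl(diphenyl)silyl]oxyethyl}-3,5-dimethyl-1,2-dioxolan-3-yl]non-2-enal | O=C/C=C/CCCCCC[C@@]1(C)C[C@](C)(CCO[Si](c2ccccc2)(c2ccccc2)C(C)(C)C)OO1 | intermediate
14 | (3Z)-hex-3-en-1-ol | CC/C=C\CCO | starting material
15 | 1-phenyl-1H-tetrazole-5-thiol | Sc1nnnn1-c2ccccc2 | starting material
16 | 5-{[(3Z)-hex-3-en-1-yl]sulfanyl}-1-phenyl-1H-tetrazole | CC/C=C\CCSc1nnnn1-c2ccccc2 | intermediate
17 | 5-{[(3Z)-hex-3-en-1-yl]sulfonyl}-1-phenyl-1H-tetrazole | CC/C=C\CCS(=O)(=O)c1nnnn1-c2ccccc2 | intermediate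
18 | tert-butyl{2-[(3S,5S)-3,5-dimethyl-5-[(7E,9E,12Z)-pentadeca-7,9,12-trien-1-yl]-1,2-dioxolan-3-yl]ethoxy}diphenylsilane | CC/C=C\C/C=C/C=C/CCCCCC[C@@]1(C)C[C@](C)(CCO[Si](c2ccccc2)(c2ccccc2)C(C)(C)C)OO1 | intermediate
19 | 2-[(3S,5S)-3,5-dimethyl-5-[(7E,9E,12Z)-pentadeca-7,9,12-trien-1-yl]-1,2-dioxolan-3-yl]ethan-1-ol | CC/C=C\C/C=C/C=C/CCCCCC[C@@]1(C)C[C@](C)(CCO)OO1 | intermediate
20 | [(3R,5S)-3,5-dimethyl-5-[(7E,9E,12Z)-pentadeca-7,9,12-trien-1-yl]-1,2-dioxolan-3-yl]acetaldehyde | CC/C=C\C/C=C/C=C/CCCCCC[C@@]1(C)C[C@](C)(CC=O)OO1 | intermediate
21 | [(3R,5S)-3,5-dimethyl-5-[(7E,9E,12Z)-pentadeca-7,9,12-trien-1-yl]-1,2-dioxolan-3-yl]acetic acid | CC/C=C\C/C=C/C=C/CCCCCC[C@@]1(C)C[C@](C)(CC(=O)O)OO1 | target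

## Step count and risks

Total step count: 14.
Longest linear sequence: 10 steps (1 → 2 → 4 → 9 → 10 → 11 → 13 → 18 → 19 → 20 → 21; the branch from 5 is equally long).

**Step 5 (key step, proposed new method).** The most likely failures are three. The ozonide may ionise at O–O and fragment instead of giving the peroxycarbenium ion. The tertiary cation at C5 may lose a proton or pick up chloride before the peroxide oxygen closes on it. The alkene may be consumed by cationic oligomerisation. The fallback uses known chemistry, sets out from 2 and returns at 9:
- Ozonolysis of 2 in CH2Cl2/MeOH at −78 °C would trap the carbonyl oxide as the hydroperoxy ketal tert-butyl[(3-hydroperoxy-3-methoxybutyl)oxy]diphenylsilane F1.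
- Silylation (Et3SiCl, imidazole, DMF) would give the silylperoxy ketal tert-butyl({3-methoxy-3-[(triethylsilyl)peroxy]butyl}oxy)diphenylsilane F2.
- SnCl4 in CH2Cl2 at −78 °C with alkene 8 would ionise the methoxy group and give 9 by the established annulation of silylperoxy ketal-derived peroxycarbenium ions with 1,1-disubstituted alkenes, the silyl group instead of formaldehyde leaving from the peroxide oxygen.

The same C3–C4 and O1–C5 bonds form, the isomer mixture and its treatment in step 6 are unchanged, and the cost is one extra step.

**Step 6.** The deprotection is safe; the risk is co-elution of the stereoisomers, because the two ring centres differ only by methyl against methylene and no chiral phase may discriminate on a useful scale. The fallback sets out from 10, taken on as the unresolved trans racemate or as the full mixture, and returns at 19: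
- The material would be carried through steps 7 to 12 unchanged.
- The resulting alcohol 19 would be acylated with (1S)-camphanic chloride (pyridine, DMAP, CH2Cl2). This gives 2-[(3S,5S)-3,5-dimethyl-5-[(7E,9E,12Z)-pentadeca-7,9,12-trien-1-yl]-1,2-dioxolan-3-yl]ethyl (1S,4R)-4,7,7-trimethyl-3-oxo-2-oxabicyclo[2.2.1]heptane-1-carboxylate F3 together with its diastereomer, 2-[(3R,5R)-3,5-dimethyl-5-[(7E,9E,12Z)-pentadeca-7,9,12-trien-1-yl]-1,2-dioxolan-3-yl]ethyl (1S,4R)-4,7,7-trimethyl-3-oxo-2-oxabicyclo[2.2.1]heptane-1-carboxylate F4.
- These are diastereomers and would be parted on silica or by crystallisation; LiOH in THF/H2O on F3 would return 19.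

Resolution then happens late and on advanced material, which is why it is the fallback.

**Step 8.** The formyl ylide is sluggish with aliphatic aldehydes; prolonged heating invites a second homologation to the dienal and thermal stress on the O–O bond. The fallback sets out from 11 and returns at 13:
- Horner–Wadsworth–Emmons reaction with triethyl phosphonoacetate (LiCl, DBU, MeCN, rt) would give ethyl (2E)-9-[(3S,5S)-5-{2-[tert-butyl(diphenyl)silyl]oxyethyl}-3,5-dimethyl-1,2-dioxolan-3-yl]non-2-enoate F5.
- i-Bu2AlH in CH2Cl2 at −78 °C, which is expected to spare a hindered di-tertiary peroxide at that temperature, would give (2E)-9-[(3S,5S)-5-{2-[tert-butyl(diphenyl)silyl]oxyethyl}-3,5-dimethyl-1,2-dioxolan-3-yl]non-2-en-1-ol F6.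
- MnO2 in CH2Cl2 would oxidise the allylic alcohol to 13.

**Step 11.** Two processes threaten it: erosion of E-selectivity at C9=C10, because conjugated aldehydes are less well-behaved partners for PT sulfones than saturated ones, and γ-deprotonation of the enal by the sulfonyl anion. The fallback sets out from 11, bypasses 13, and returns at 18. It forms C7=C8 with a phosphonate that already holds the (E)-C9=C10 and (Z)-C12=C13 bonds:
- Prop-2-yn-1-ol and commercial (2Z)-1-bromopent-2-ene (CuI, NaI, K2CO3, DMF) would give (5Z)-oct-5-en-2-yn-1-ol F7.
- LiAlH4 in THF would reduce the propargylic alcohol trans-selectively to (2E,5Z)-octa-2,5-dien-1-ol F8.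
- PBr3 in Et2O at 0 °C would give (2E,5Z)-1-bromoocta-2,5-diene F9.
- Michaelis–Arbuzov reaction with P(OEt)3 would give diethyl [(2E,5Z)-octa-2,5-dien-1-yl]phosphonate F10.
- Deprotonation of F10 with LiN(SiMe3)2 in THF at −78 °C and addition of 11 would give 18 by an E-selective Horner–Wadsworth–Emmons reaction of an allylic phosphonate.

**Step 13.** The β-peroxy aldehyde 20 may open by elimination of the ring oxygen during work-up or on contact with silica or traces of base. The fallback sets out from 19 and returns at 21: catalytic TEMPO with PhI(OAc)2 in MeCN/H2O would oxidise the alcohol through the hydrated aldehyde to the acid in one flask under mildly acidic conditions, so 20 is never isolated. This fallback makes no new compound (F0).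

## Further compounds

F1 | step 5 | tert-butyl[(3-hydroperoxy-3-methoxybutyl)oxy]diphenylsilane (racemic) | COC(C)(CCO[Si](c1ccccc1)(c1ccccc1)C(C)(C)C)OO
F2 | step 5 | tert-butyl({3-methoxy-3-[(triethylsilyl)peroxy]butyl}oxy)diphenylsilane (racemic) | COC(C)(CCO[Si](c1ccccc1)(c1ccccc1)C(C)(C)C)OO[Si](CC)(CC)CC
F3 | step 6 | 2-[(3S,5S)-3,5-dimethyl-5-[(7E,9E,12Z)-pentadeca-7,9,12-trien-1-yl]-1,2-dioxolan-3-yl]ethyl (1S,4R)-4,7,7-trimethyl-3-oxo-2-oxabicyclo[2.2.1]heptane-1-carboxylate | CC/C=C\C/C=C/C=C/CCCCCC[C@@]1(C)C[C@](C)(CCOC(=O)[C@@]23CC[C@@](C)(C(=O)O2)C3(C)C)OO1
F4 | step 6 | 2-[(3R,5R)-3,5-dimethyl-5-[(7E,9E,12Z)-pentadeca-7,9,12-trien-1-yl]-1,2-dioxolan-3-yl]ethyl (1S,4R)-4,7,7-trimethyl-3-oxo-2-oxabicyclo[2.2.1]heptane-1-carboxylate | CC/C=C\C/C=C/C=C/CCCCCC[C@]1(C)C[C@@](C)(CCOC(=O)[C@@]23CC[C@@](C)(C(=O)O2)C3(C)C)OO1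
F5 | step 8 | ethyl (2E)-9-[(3S,5S)-5-{2-[tert-butyl(diphenyl)silyl]oxyethyl}-3,5-dimethyl-1,2-dioxolan-3-yl]non-2-enoate | CCOC(=O)/C=C/CCCCCC[C@@]1(C)C[C@](C)(CCO[Si](c2ccccc2)(c2ccccc2)C(C)(C)C)OO1
F6 | step 8 | (2E)-9-[(3S,5S)-5-{2-[tert-butyl(diphenyl)silyl]oxyethyl}-3,5-dimethyl-1,2-dioxolan-3-yl]non-2-en-1-ol | OC/C=C/CCCCCC[C@@]1(C)C[C@](C)(CCO[Si](c2ccccc2)(c2ccccc2)C(C)(C)C)OO1
F7 | step 11 | (5Z)-oct-5-en-2-yn-1-ol | OCC#CC/C=C\CC
F8 | step 11 | (2E,5Z)-octa-2,5-dien-1-ol | OC/C=C/C/C=C\CC
F9 | step 11 | (2E,5Z)-1-bromoocta-2,5-diene | BrC/C=C/C/C=C\CC
F10 | step 11 | diethyl [(2E,5Z)-octa-2,5-dien-1-yl]phosphonate | CCOP(=O)(OCC)C/C=C/C/C=C\CC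
F0 | step 13 | none | none
A1 | alternative 1 | (2R,2'R)-2,2'-methanediylbis(2-methyloxetane) | O1CC[C@]1(C)C[C@@]2(C)CCO2
A2 | alternative 1 | 2,2'-[(3S,5S)-3,5-dimethyl-1,2-dioxolane-3,5-diyl]diethanol | OCC[C@@]1(C)C[C@](C)(CCO)OO1
A3 | alternative 2 | 3,5-dimethoxy-3,5-dimethyl-1,2-dioxolane | COC1(C)CC(C)(OC)OO1
A4 | alternative 2 | [(1-methoxyethenyl)oxy]trimethylsilane | C=C(OC)O[Si](C)(C)C
A5 | alternative 2 | trimethyl(prop-2-en-1-yl)silane | C=CC[Si](C)(C)C
A6 | alternative 2 | methyl 2-[(3R,5S)-3,5-dimethyl-5-(prop-2-en-1-yl)-1,2-dioxolan-3-yl]acetate | C=CC[C@@]1(C)C[C@](C)(CC(=O)OC)OO1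
A7 | alternative 3 | (4S)-6-{[tert-butyl(diphenyl)silyl]oxy}-4-methyl-4-[(triethylsilyl)peroxy]hexan-2-one | CC(=O)C[C@](C)(CCO[Si](c1ccccc1)(c1ccccc1)C(C)(C)C)OO[Si](CC)(CC)CC
A8 | alternative 3 | tert-butyl{2-[(3S,5S)-3,5-dimethyl-5-(prop-2-en-1-yl)-1,2-dioxolan-3-yl]ethoxy}diphenylsilane | C=CC[C@@]1(C)C[C@](C)(CCO[Si](c2ccccc2)(c2ccccc2)C(C)(C)C)OO1
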